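The lower, aromatic triterpenoid half is made de novo and joined at the end to commercial pristimerin by a biomimetic hetero-Diels–Alder reaction. Everything rests on a [3+3] disconnection of its ring E across the ring-fusion bond C17′–C18′ and the opposite bond C20′–C21′: C18′–C19′–C20′ is an α-methyl β-keto ester (the C19′ carbonyl activates both flanks), C17′–C22′–C21′ an enyne. In one flask, acid generates the C17′ propargylic cation that the C18′ enol captures (ring D), and manganese triacetate then joins C20′ to the alkyne terminus C21′ (ring E). The precursor is a ring-C enol triflate carrying only the two side chains on its adjacent quaternary carbons C13′ and C14′.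

Key step: step 9

Remark 1 (numbering): locants follow the celastroid (24-nor-D:A-friedooleanane) skeleton; in steps 1–18 they refer to the lower half with the primes dropped; α is the face of the C13 methyl, β the face of the C9, C14, C17 and C20 methyls.

Remark 2 (assumptions): (E)-3-methylpent-2-en-4-yn-1-ol, 2,3-dimethylcyclohex-2-en-1-one, 2,3-dimethoxytoluene and pristimerin are taken as commercial; the ligand enantiomer in step 3 is the one that gives the (2S,3S) ketone.

Step 1
Reactants: 1 (E)-3-methylpent-2-en-4-yn-1-ol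
Product: 2 (E)-3-methyl-5-(trimethylsilyl)pent-2-en-4-yn-1-ol
Conditions: n-BuLi (2.1 equiv), THF, −78 °C; Me3SiCl (2.1 equiv); then 1 M HCl, rt
Reagents that add atoms: chlorotrimethylsilane, C[Si](C)(C)Cl
Why: Double deprotonation, bis-silylation and selective acidic cleavage of the silyl ether (C-silylation of a terminal alkyne) mask the acidic acetylenic hydrogen for the later enolate steps.

Step 2
Reactants: 2 (E)-3-methyl-5-(trimethylsilyl)pent-2-en-4-yn-1-ol
Product: 3 (E)-(5-bromo-3-methylpent-3-en-1-yn-1-yl)trimethylsilane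
Conditions: CBr4, PPh3, CH2Cl2, 0 °C
Reagents that add atoms: tetrabromomethane, BrC(Br)(Br)Br
Why: The Appel bromination turns the primary allylic alcohol into the allylic bromide without allylic transposition or loss of the E geometry.

Step 3
Reactants: 3 (E)-(5-bromo-3-methylpent-3-en-1-yn-1-yl)trimethylsilane; 4 2,3-dimethylcyclohex-2-en-1-one; 5 vinylmagnesium bromide
Product: 7 (2S,3S)-3-ethenyl-2,3-dimethyl-2-[(2E)-3-methyl-5-(trimethylsilyl)pent-2-en-4-yn-1-yl]cyclohexan-1-one (ring C: C1 = C8; C2 = C14; C3 = C13), via bromomagnesium enolate 6 (not isolated)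
Conditions: Cu(OTf)2 (3 mol%), C2-symmetric chiral imidazolinium chloride (NHC precursor, 4 mol%), Et2O, 0 °C; then 3, DMPU, 0 °C → rt
Reagents that add atoms: none
Why: Copper–NHC-catalysed enantioselective conjugate addition of the Grignard reagent to the trisubstituted enone sets C13 by catalyst control, and the regiodefined magnesium enolate is C-alkylated by the allylic bromide anti to the newly introduced axial vinyl group, which places C15 trans to C18 at C14.

Step 4
Reactants: 7 (2S,3S)-ketone
Product: 8 (2S,3S)-3-ethenyl-2,3,6-trimethyl-2-[(2E)-3-methyl-5-(trimethylsilyl)pent-2-en-4-yn-1-yl]cyclohexan-1-one (C9 methyl; both C6 epimers)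
Conditions: LiN(i-Pr)2, THF, −78 °C; MeI
Reagents that add atoms: iodomethane, CI
Why: Enolate alkylation is regiospecific because C9 is the only enolisable position (C14 is quaternary), and the C9 configuration is irrelevant since C9 becomes sp2 in step 5.

Step 5
Reactants: 8 C9-methyl ketone
Product: 9 (5S,6S)-5-ethenyl-2,5,6-trimethyl-6-[(2E)-3-methyl-5-(trimethylsilyl)pent-2-en-4-yn-1-yl]cyclohex-1-en-1-yl trifluoromethanesulfonate
Conditions: KN(SiMe3)2, THF, −78 °C; PhNTf2; aq. NH4Cl
Reagents that add atoms: N-phenylbis(trifluoromethanesulfonimide), O=S(=O)(N(c1ccccc1)S(=O)(=O)C(F)(F)F)C(F)(F)F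
Why: O-Triflation of the only possible enolate gives an enol triflate that removes the enolisable ring-C ketone before the cationic key step and later serves as the handle for attaching ring A.

Step 6
Reactants: 9 enol triflate
Product: 10 5-(2-hydroxyethyl)-2,5,6-trimethyl-6-[(2E)-3-methylpent-2-en-4-yn-1-yl]cyclohex-1-en-1-yl trifluoromethanesulfonate (C13 and C14 as in 9)
Conditions: 9-BBN, THF, 0 °C → rt; then NaOH, H2O2, MeOH–H2O, 0 °C
Reagents that add atoms: hydrogen peroxide, OO
Why: Anti-Markovnikov hydroboration–oxidation selects the monosubstituted vinyl group over the trisubstituted enyne alkene, the silyl alkyne and the electron-poor enol triflate, and the alkaline work-up also removes the alkynyl silyl group (protiodesilylation).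

Step 7
Reactants: 10 primary alcohol
Product: 11 {1,2,4-trimethyl-2-[(2E)-3-methylpent-2-en-4-yn-1-yl]-3-(trifluoromethanesulfonyloxy)cyclohex-3-en-1-yl}acetic acid (C13 and C14 as in 9)
Conditions: TEMPO (20 mol%), PhI(OAc)2 (2.5 equiv), MeCN–H2O, rt
Reagents that add atoms: water, O
Why: Oxoammonium-mediated oxidation takes the primary alcohol through the aldehyde hydrate to the carboxylic acid and leaves alkyne, alkene and enol triflate untouched.

Step 8
Reactants: 11 carboxylic acid
Product: 13 methyl 2-methyl-3-oxo-4-{1,2,4-trimethyl-2-[(2E)-3-methylpent-2-en-4-yn-1-yl]-3-(trifluoromethanesulfonyloxy)cyclohex-3-en-1-yl}butanoate (C20 epimers), via acyl imidazolide 12 (not isolated)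
Conditions: CDI, THF, rt; then LiCH(CH3)CO2Me (3 equiv, from methyl propanoate and LiN(i-Pr)2), THF, −78 °C; aq. NH4Cl
Reagents that add atoms: methyl propanoate, CCC(=O)OC
Why: Crossed Claisen condensation of the lithium ester enolate with the acyl imidazolide gives the α-methyl β-keto ester and so installs C20 with both of its final substituents.

Step 9
Reactants: 13 α-methyl β-keto ester with enyne side chain
Product: 15 tricyclic (rings C, D, E) keto ester: 8-triflyloxy-Δ8(9); Δ21; 19-oxo; 13α-Me; 14β-Me; 17β-Me; 18β-H; 20β-Me; 20α-CO2Me, via ring-D alkyne 14 (not isolated)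
Conditions: TfOH (10 mol%), (CF3)2CHOH–CH2Cl2, −20 → 0 °C; then NaOAc, Mn(OAc)3·2H2O (2.2 equiv), AcOH–EtOH, 70 °C
Reagents that add atoms: none
Why: TfOH protonates the conjugated enyne at C16 and the tertiary propargylic cation at C17 is captured by C18 of the ketone enol (cation–olefin cyclisation terminated by an enol, a Prins/Conia-type carbocyclisation; ring D by a 6-endo-trig closure with respect to the protonated alkene, enol-exo), giving 14; trivalent manganese then oxidises the α-methyl β-keto ester to the C20 radical, which adds to the alkyne terminus C21 (oxidative free-radical cyclisation of an unsaturated β-keto ester; ring E by 6-endo-dig closure), and the vinyl radical at C22 abstracts hydrogen from ethanol. C17 is set in the chair transition state of ring D, trans-fused to ring C, in which the slim ethynyl group rather than the methyl group takes the axial site syn to the axial C13 methyl, so that C22 becomes α and the C17 methyl β. C18 is set in the same closure with the acyl branch equatorial (18β-H) and, being α to the C19 ketone, can equilibrate to this cis D/E arrangement. C20 is set in the radical closure: the tether delivers C21 to the face of the planar radical opposite to C13, and the radical reacts in the geometry with the ester anti to the ketone oxygen, which leaves CO2Me α and the methyl β. The step needs C18 and not the more enolised C20 to attack the cation, which the tether secures (C20 attack would close an eight-membered ring) together with the enol triflate at C8 that has removed the competing ring-C enol, and it needs 6-endo rather than 5-exo attack on the alkyne, which the unhindered terminal carbon next to quaternary C17 favours.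

Step 10
Reactants: 15 tricyclic keto ester
Product: 16 the 19-hydroxy ester (C19 epimers)
Conditions: NaBH4, CeCl3·7H2O, MeOH, 0 °C
Reagents that add atoms: none
Why: Luche-type hydride reduction takes the C19 ketone to the alcohol while ester, alkene and enol triflate are inert, and the carbinol configuration is irrelevant because the oxygen is removed.

Step 11
Reactants: 16 19-hydroxy ester
Product: 17 the 19-O-[(methylsulfanyl)carbonothioyl] derivative (S-methyl xanthate)
Conditions: KN(SiMe3)2, THF, −78 °C; CS2; MeI
Reagents that add atoms: carbon disulfide, S=C=S; iodomethane, CI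
Why: Xanthate formation from the potassium alkoxide at low temperature activates the hindered alcohol for radical deoxygenation and avoids retro-aldol cleavage of the β-hydroxy ester.

Step 12
Reactants: 17 xanthate
Product: 18 the 19-deoxy tricyclic ester enol triflate (C19 methylene; Δ21)
Conditions: Bu3SnH, AIBN, toluene, 100 °C
Reagents that add atoms: none
Why: Barton–McCombie radical deoxygenation turns the secondary xanthate into the C19 methylene, and enol triflate, ester and the isolated ring-E alkene do not enter the stannyl radical chain.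

Step 13
Reactants: 19 2,3-dimethoxytoluene
Product: 20 1-bromo-3,4-dimethoxy-2-methylbenzene
Conditions: NBS, MeCN, 0 °C → rt
Reagents that add atoms: N-bromosuccinimide, O=C1CCC(=O)N1Br
Why: Electrophilic aromatic bromination occurs para to the unhindered, coplanar methoxy group and ortho to the methyl group, the most activated position.

Step 14
Reactants: 20 1-bromo-3,4-dimethoxy-2-methylbenzene
Product: 21 1-ethenyl-3,4-dimethoxy-2-methylbenzene
Conditions: 4,4,5,5-tetramethyl-2-vinyl-1,3,2-dioxaborolane, Pd(dppf)Cl2 (3 mol%), K2CO3, dioxane–H2O, 80 °C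
Reagents that add atoms: vinylboronic acid pinacol ester, C=CB1OC(C)(C)C(C)(C)O1
Why: Suzuki–Miyaura vinylation of the aryl bromide gives the styrene that carries C6, C7 and ring A.

Step 15
Reactants: 18 19-deoxy enol triflate; 21 1-ethenyl-3,4-dimethoxy-2-methylbenzene
Product: 23 the 8-[2-(3,4-dimethoxy-2-methylphenyl)ethyl]-Δ8(9) tricyclic ester (tetrasubstituted C8=C9; Δ21), via B-(2-arylethyl)-9-borabicyclononane 22 (not isolated)
Conditions: 21, 9-BBN, THF, rt; then 18, Pd(dppf)Cl2 (5 mol%), K3PO4 (aq.), DMF–THF, 60 °C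
Reagents that add atoms: none
Why: Anti-Markovnikov hydroboration of the styrene and B-alkyl Suzuki–Miyaura coupling with the enol triflate attach the C6–C7 bridge and ring A to C8.

Step 16
Reactants: 23 arylethyl diene ester
Product: 24 the 21,22-dihydro compound (only the tetrasubstituted C8=C9 alkene left)
Conditions: H2 (1 atm), Pd/C, EtOAc, rt
Reagents that add atoms: none
Why: Heterogeneous hydrogenation saturates the cis-disubstituted C21=C22 alkene, whereas the tetrasubstituted C8=C9 alkene next to quaternary C14 is too hindered to react, and no stereocentre is created.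

Step 17
Reactants: 24 arylethyl alkene
Product: 25 methyl 2,3-dimethoxy-24-nor-D:A-friedooleana-1,3,5(10)-trien-29-oate (7,8-dihydropristimerol dimethyl ether; 8α-H; 9β-Me)
Conditions: TfOH (20 mol%), CH2Cl2, −40 → 0 °C
Reagents that add atoms: none
Why: In this cyclialkylation (intramolecular Friedel–Crafts alkylation of an arylethyl cyclohexene) protonation at C8 from the α-face gives the tertiary C9 cation, which the arene carbon para to the C3 methoxy group attacks from the α-face anti to the axial C14 methyl, so that ring B closes trans-fused with 8α-H and 9β-methyl.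

Step 18
Reactants: 25 dimethyl ether
Product: 26 methyl 2,3-dihydroxy-24-nor-D:A-friedooleana-1,3,5(10)-trien-29-oate (7,8-dihydropristimerol)
Conditions: BBr3 (3 equiv), CH2Cl2, −78 → 0 °C; H2O
Reagents that add atoms: none
Why: Boron tribromide cleaves the two aryl methyl ethers, while the neopentyl-type tertiary methyl ester reacts much more slowly at this temperature.

Step 19
Reactants: 26 7,8-dihydropristimerol; 27 pristimerin
Product: 29 CNP0154412.1, via o-quinone 28 (not isolated)
Conditions: Ag2O (2 equiv), 27 (2 equiv), Na2SO4, CH2Cl2, rt, dark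
Reagents that add atoms: none
Why: Ag2O oxidises the catechol to the o-quinone, whose O=C–C=O unit adds as heterodiene to the electron-rich C3=C4 enol double bond of pristimerin (inverse-electron-demand hetero-Diels–Alder reaction, the biomimetic union of this dimer family) from the α-face anti to the 9β-methyl group, C4 bonding to the oxygen on C3′ and the new hemiketal carbon C3 to the oxygen on C2′, which sets the cis-fused dioxane stereocentres C3 and C4.

Compound list

1 | (E)-3-methylpent-2-en-4-yn-1-ol | OC/C=C(\C)C#C | starting material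
2 | (E)-3-methyl-5-(trimethylsilyl)pent-2-en-4-yn-1-ol | OC/C=C(\C)C#C[Si](C)(C)C | intermediate
3 | (E)-(5-bromo-3-methylpent-3-en-1-yn-1-yl)trimethylsilane | BrC/C=C(\C)C#C[Si](C)(C)C | intermediate
4 | 2,3-dimethylcyclohex-2-en-1-one | CC1=C(C)C(=O)CCC1 | starting material
5 | vinylmagnesium bromide | C=C[Mg]Br | starting material
6 | bromomagnesium enolate of (3S)-3-ethenyl-2,3-dimethylcyclohexanone | CC1=C(O[Mg]Br)CCC[C@@]1(C)C=C | intermediate (not isolated)
7 | (2S,3S)-3-ethenyl-2,3-dimethyl-2-[(2E)-3-methyl-5-(trimethylsilyl)pent-2-en-4-yn-1-yl]cyclohexan-1-one | O=C1CCC[C@@](C)(C=C)[C@]1(C)C/C=C(\C)C#C[Si](C)(C)C | intermediate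
8 | (2S,3S)-3-ethenyl-2,3,6-trimethyl-2-[(2E)-3-methyl-5-(trimethylsilyl)pent-2-en-4-yn-1-yl]cyclohexan-1-one (C6 epimers) | O=C1C(C)CC[C@@](C)(C=C)[C@]1(C)C/C=C(\C)C#C[Si](C)(C)C | intermediate
9 | (5S,6S)-5-ethenyl-2,5,6-trimethyl-6-[(2E)-3-methyl-5-(trimethylsilyl)pent-2-en-4-yn-1-yl]cyclohex-1-en-1-yl trifluoromethanesulfonate | CC1=C(OS(=O)(=O)C(F)(F)F)[C@@](C)(C/C=C(\C)C#C[Si](C)(C)C)[C@](C)(C=C)CC1 | intermediate
10 | 5-(2-hydroxyethyl)-2,5,6-trimethyl-6-[(2E)-3-methylpent-2-en-4-yn-1-yl]cyclohex-1-en-1-yl trifluoromethanesulfonate (C13, C14 as in 9) | CC1=C(OS(=O)(=O)C(F)(F)F)[C@@](C)(C/C=C(\C)C#C)[C@](C)(CCO)CC1 | intermediate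
11 | {1,2,4-trimethyl-2-[(2E)-3-methylpent-2-en-4-yn-1-yl]-3-(trifluoromethanesulfonyloxy)cyclohex-3-en-1-yl}acetic acid | CC1=C(OS(=O)(=O)C(F)(F)F)[C@@](C)(C/C=C(\C)C#C)[C@](C)(CC(=O)O)CC1 | intermediate
12 | acyl imidazolide of 11 | CC1=C(OS(=O)(=O)C(F)(F)F)[C@@](C)(C/C=C(\C)C#C)[C@](C)(CC(=O)n2ccnc2)CC1 | intermediate (not isolated)
13 | methyl 2-methyl-3-oxo-4-{1,2,4-trimethyl-2-[(2E)-3-methylpent-2-en-4-yn-1-yl]-3-(trifluoromethanesulfonyloxy)cyclohex-3-en-1-yl}butanoate (C20 epimers) | CC1=C(OS(=O)(=O)C(F)(F)F)[C@@](C)(C/C=C(\C)C#C)[C@](C)(CC(=O)C(C)C(=O)OC)CC1 | intermediate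
14 | ring-C/D bicyclic enol triflate with 17α-ethynyl, 17β-methyl and 18β-H, C18 bearing the 2-(methoxycarbonyl)propanoyl group | CC1=C(OS(=O)(=O)C(F)(F)F)[C@@]2(C)CC[C@@](C)(C#C)[C@@H](C(=O)C(C)C(=O)OC)[C@]2(C)CC1 | intermediate (not isolated)
15 | ring-C/D/E tricyclic keto ester (8-triflyloxy-Δ8(9), Δ21, 19-oxo; 13α-Me, 14β-Me, 17β-Me, 18β-H, 20β-Me, 20α-CO2Me) | CC1=C(OS(=O)(=O)C(F)(F)F)[C@@]2(C)CC[C@@]3(C)C=C[C@@](C)(C(=O)OC)C(=O)[C@H]3[C@]2(C)CC1 | intermediate
16 | 19-hydroxy derivative of 15 (C19 epimers) | CC1=C(OS(=O)(=O)C(F)(F)F)[C@@]2(C)CC[C@@]3(C)C=C[C@@](C)(C(=O)OC)C(O)[C@H]3[C@]2(C)CC1 | intermediate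
17 | 19-O-[(methylsulfanyl)carbonothioyl] derivative of 16 | CC1=C(OS(=O)(=O)C(F)(F)F)[C@@]2(C)CC[C@@]3(C)C=C[C@@](C)(C(=O)OC)C(OC(=S)SC)[C@H]3[C@]2(C)CC1 | intermediate
18 | 19-deoxy tricyclic ester enol triflate (Δ8(9), Δ21) | CC1=C(OS(=O)(=O)C(F)(F)F)[C@@]2(C)CC[C@@]3(C)C=C[C@@](C)(C(=O)OC)C[C@H]3[C@]2(C)CC1 | intermediate
19 | 2,3-dimethoxytoluene | COc1cccc(C)c1OC | starting material
20 | 1-bromo-3,4-dimethoxy-2-methylbenzene | COc1ccc(Br)c(C)c1OC | intermediate
21 | 1-ethenyl-3,4-dimethoxy-2-methylbenzene | C=Cc1ccc(OC)c(OC)c1C | intermediate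
22 | 9-[2-(3,4-dimethoxy-2-methylphenyl)ethyl]-9-borabicyclo[3.3.1]nonane | COc1ccc(CCB2C3CCCC2CCC3)c(C)c1OC | intermediate (not isolated)
23 | 8-[2-(3,4-dimethoxy-2-methylphenyl)ethyl] tricyclic ester (Δ8(9), Δ21) | CC1=C(CCc2ccc(OC)c(OC)c2C)[C@@]3(C)CC[C@@]4(C)C=C[C@@](C)(C(=O)OC)C[C@H]4[C@]3(C)CC1 | intermediate
24 | 21,22-dihydro derivative of 23 (Δ8(9) only) | CC1=C(CCc2ccc(OC)c(OC)c2C)[C@@]3(C)CC[C@@]4(C)CC[C@@](C)(C(=O)OC)C[C@H]4[C@]3(C)CC1 | intermediate
25 | methyl 2,3-dimethoxy-24-nor-D:A-friedooleana-1,3,5(10)-trien-29-oate (8α-H) | COc1cc2c(c(C)c1OC)CC[C@H]3[C@@]2(C)CC[C@@]4(C)[C@@H]5C[C@](C)(C(=O)OC)CC[C@]5(C)CC[C@]34C | intermediate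
26 | methyl 2,3-dihydroxy-24-nor-D:A-friedooleana-1,3,5(10)-trien-29-oate (7,8-dihydropristimerol) | Oc1cc2c(c(C)c1O)CC[C@H]3[C@@]2(C)CC[C@@]4(C)[C@@H]5C[C@](C)(C(=O)OC)CC[C@]5(C)CC[C@]34C | intermediate
27 | pristimerin | CC1=C(C(=O)C=C2C1=CC=C3[C@]2(CC[C@@]4([C@@]3(CC[C@@]5([C@H]4C[C@](CC5)(C)C(=O)OC)C)C)C)C)O | starting material
28 | o-quinone of 26 (2,3-dioxo-1(10),4-diene) | O=C1C=C2C(=C(C)C1=O)CC[C@H]3[C@@]2(C)CC[C@@]4(C)[C@@H]5C[C@](C)(C(=O)OC)CC[C@]5(C)CC[C@]34C | intermediate (not isolated)
29 | CNP0154412.1 | COC(=O)[C@]1(C)CC[C@]2(C)CC[C@]3(C)C4=CC=C5C(=CC(=O)[C@@]6(O)Oc7cc8c(c(C)c7O[C@@]56C)CC[C@H]5[C@@]8(C)CC[C@@]6(C)[C@@H]7C[C@](C)(C(=O)OC)CC[C@]7(C)CC[C@]56C)[C@]4(C)CC[C@@]3(C)[C@@H]2C1 | target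

Total step count: 19. Longest linear sequence: 17 steps (steps 1–12 and 15–19, from 1).

Steps most likely to fail

Step 9. The C18 enol is only a minor tautomer of the β-keto ester, so the cation may be lost to elimination or oligomerisation, and in the radical stage 5-exo closure or over-oxidation may compete with the 6-endo closure. The fallback sets out from 13 and runs the two closures separately. The acid stage is carried out alone (TfOH, (CF3)2CHOH–CH2Cl2) and the ring-D alkyne 14 is isolated. 14 is converted with t-BuMe2SiOTf and Et3N into the silyl enol ether of its β-keto ester F1. F1 is closed by the tungsten-vinylidene 6-endo-dig carbocyclisation of ω-alkynyl silyl enol ethers (W(CO)6, hν, THF–H2O), which comes back to the route at 15.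

Step 17. Protonation of the tetrasubstituted alkene at C9 instead of C8 would give the C8 cation, which can undergo Wagner–Meerwein shifts of the C14 substituents or spiro-cyclisation, and the facial selectivity at C9 may be poor. The fallback sets out from 24 and fixes the C8 hydrogen before any cation is formed. Syn-hydroboration–oxidation from the α-face (BH3·SMe2, THF; NaOH, H2O2) gives the 9α-hydroxy-8α-H tertiary alcohol F2. Ionisation of F2 with BF3·OEt2 (CH2Cl2, −40 °C) generates the C9 cation directly, and the arene closes ring B anti to the C14 methyl, which comes back to the route at 25.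

Step 3. The enantioselectivity of the copper-catalysed addition to the α-methylated enone may be low, and the facial selectivity of the enolate alkylation next to the new quaternary centre may be poor. The fallback sets out from 4, 5 and 3 and replaces asymmetric catalysis by resolution. The same conjugate addition–alkylation is run with an achiral catalyst (CuBr·SMe2, THF; then 3, DMPU) to give racemic ketone F3. F3 is resolved by preparative chromatography on a chiral stationary phase, which comes back to the route at 7.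

Further compounds

F1 | step 9 | tert-butyldimethylsilyl enol ether of the β-keto ester of 14 | CC1=C(OS(=O)(=O)C(F)(F)F)[C@@]2(C)CC[C@@](C)(C#C)[C@@H](C(O[Si](C)(C)C(C)(C)C)=C(C)C(=O)OC)[C@]2(C)CC1
F2 | step 17 | 9α-hydroxy-8α-H tertiary alcohol from 24 (ring B open) | C[C@]1(O)[C@H](CCc2ccc(OC)c(OC)c2C)[C@@]3(C)CC[C@@]4(C)CC[C@@](C)(C(=O)OC)C[C@H]4[C@]3(C)CC1
F3 | step 3 | racemic 7 (2RS,3RS; one enantiomer drawn) | O=C1CCC[C@@](C)(C=C)[C@]1(C)C/C=C(\C)C#C[Si](C)(C)C
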